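**Stereochemistry note.** Kuwanon T (15) has no stereocentres and no E/Z alkenes, so no stereochemical control is needed. The only stereocentres in the route (the carbinol in 7 and the diketone CH in 14) are destroyed in the next step.

## Retrosynthesis
- Kuwanon T (15) comes from a 1,3-diketone (14) by acid-mediated cyclodehydration, which closes ring C, with global MOM removal.
- Diketone 14 comes from a late Baker–Venkataraman-type coupling of two C12-skeleton fragments: the A-ring ketone 8 and the B-ring aroyl chloride 13.
- Ketone 8 is built from resorcinol by C5 C–H borylation and oxidation (giving the phloroglucinol pattern), Casnati ortho-formylation, then Grignard addition and oxidation.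
- Acid chloride 13 is built from the same bis-MOM resorcinol by C2 prenylation, C4 formylation (both by directed lithiation), Pinnick oxidation and acid chloride formation.

## Route

**Step 1**
Reactants: 1 resorcinol
Product: 2 1,3-bis(methoxymethoxy)benzene
Conditions: NaH, MOMCl, THF/DMF, 0 °C → rt
Reagents that add atoms: chloromethyl methyl ether, COCCl
Why: Williamson-type acetal protection. MOM ethers survive organolithiums, Ir catalysis, Grignards and base, and are removed at the end.

**Step 2**
Reactants: 2
Product: 3 2-[3,5-bis(MOMO)phenyl]-4,4,5,5-tetramethyl-1,3,2-dioxaborolane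
Conditions: [Ir(cod)OMe]2 (1.5 mol%), dtbpy (3 mol%), B2pin2, THF, 80 °C
Reagents that add atoms: bis(pinacolato)diboron, CC1(C)OB(OC1(C)C)B1OC(C)(C)C(C)(C)O1
Why: Ir-catalysed C–H borylation is sterically controlled and goes only to C5, which is meta to both OMOM groups. This is the position that becomes the third oxygenated carbon of ring A.

**Step 3**
Reactants: 3
Product: 4 3,5-bis(methoxymethoxy)phenol
Conditions: 30% aq. H2O2, aq. NaOH, THF, 0 °C → rt; NH4Cl work-up
Reagents that add atoms: hydrogen peroxide, OO
Why: oxidative C–B to C–O conversion (boronate oxidation with retention). It gives the symmetric phloroglucinol-type phenol.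

**Step 4**
Reactants: 4
Product: 5 2-hydroxy-4,6-bis(methoxymethoxy)benzaldehyde
Conditions: MgCl2, Et3N, (CH2O)n, MeCN, 80 °C
Reagents that add atoms: paraformaldehyde (formaldehyde), C=O
Why: Casnati–Skattebøl ortho-formylation through a magnesium phenoxide. Both ortho positions are equivalent, so there is no regiochemical issue.

**Step 5**
Reactants: 5; 6 5-bromo-2-methylpent-2-ene (CC(C)=CCCBr)
Product: 7 1-[2-hydroxy-4,6-bis(MOMO)phenyl]-5-methylhex-4-en-1-ol (racemic)
Conditions: 6 + Mg, THF, reflux, to make the Grignard reagent; then add 5 (Grignard in excess, ≥3 equiv), THF, 0 °C → rt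
Reagents that add atoms: none (the C6 chain comes from 6)
Why: Grignard 1,2-addition to the aldehyde as its magnesium phenoxide; the phenol consumes one equivalent. The new carbinol centre is racemic and is removed in step 6. The homoallylic Grignard does not rearrange.

**Step 6**
Reactants: 7
Product: 8 1-[2-hydroxy-4,6-bis(MOMO)phenyl]-5-methylhex-4-en-1-one
Conditions: activated MnO2, CH2Cl2, rt
Reagents that add atoms: none
Why: MnO2 selectively oxidises the electron-rich 2-hydroxybenzylic alcohol and leaves the alkene, MOM groups and phenol untouched. The carbinol stereocentre is lost.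

**Step 7**
Reactants: 2; 9 prenyl bromide (CC(C)=CCBr)
Product: 10 2-prenyl-1,3-bis(methoxymethoxy)benzene
Conditions: n-BuLi, THF, 0 °C; then CuI (10 mol%), 9, −78 °C → rt
Reagents that add atoms: none (prenyl comes from 9)
Why: directed ortho-metalation goes at C2, between the two MOM-ether oxygens (the most acidic and best chelated site). Cu-catalysed SN2 alkylation gives the linear prenyl group.

**Step 8**
Reactants: 10
Product: 11 2,4-bis(MOMO)-3-prenylbenzaldehyde
Conditions: n-BuLi, TMEDA, THF, −20 °C; then DMF, −78 °C → rt; NH4Cl work-up
Reagents that add atoms: N,N-dimethylformamide, CN(C)C=O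
Why: directed ortho-lithiation at C4, ortho to an OMOM group, followed by formylation. C2 is blocked, and C4 and C6 are equivalent. The CHO ends up ortho to one OMOM and para to the other, matching the 2',4'-dioxygenated-3'-prenyl B ring.

**Step 9**
Reactants: 11
Product: 12 2,4-bis(MOMO)-3-prenylbenzoic acid
Conditions: NaClO2, NaH2PO4, 2-methyl-2-butene, t-BuOH/H2O, rt
Reagents that add atoms: sodium chlorite, [Na+].[O-]Cl=O
Why: Pinnick oxidation. The buffer keeps the pH mild enough for the MOM groups, and the alkene scavenger protects the prenyl double bond from HOCl.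

**Step 10**
Reactants: 12
Product: 13 2,4-bis(MOMO)-3-prenylbenzoyl chloride
Conditions: Ghosez reagent, CH2Cl2, 0 °C → rt, 1 h; concentrate, use crude
Reagents that add atoms: 1-chloro-N,N,2-trimethylpropenylamine, CC(C)=C(Cl)N(C)C
Why: this converts the acid to the acid chloride under neutral conditions, with no HCl to cleave the MOM groups or cyclise the prenyl group.

**Step 11 (fragment coupling)**
Reactants: 8; 13
Product: 14 1-[2-hydroxy-4,6-bis(MOMO)phenyl]-3-[2,4-bis(MOMO)-3-prenylphenyl]-2-prenylpropane-1,3-dione
Conditions: 8, LiHMDS (3.2 equiv), THF, −78 °C; add 13 (1.3 equiv); −78 °C → rt, 4 h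
Reagents that add atoms: none (the aroyl group comes from 13)
Why: one-pot Baker–Venkataraman acylation. The phenoxide is O-aroylated by 13, the α-CH2 enolate then attacks the ester C=O through a six-membered transition state, and acyl transfer gives the 1,3-diketone. This installs C2 (with its B ring) and the 3-prenyl carbon; the labile CH stereocentre is lost in step 12.

**Step 12**
Reactants: 14
Product: 15 Kuwanon T
Conditions: 3 M aq. HCl, MeOH/THF (4:1), 50 °C, 6 h
Reagents that add atoms: none
Why: acid-catalysed cyclodehydration of the o-hydroxyaryl 1,3-diketone (flavone ring closure) together with hydrolysis of all four MOM acetals. These are mild conditions, and the prenyl alkenes are not expected to cyclise onto the phenols.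

## Compound list
1 | resorcinol | Oc1cccc(O)c1 | starting material
2 | 1,3-bis(methoxymethoxy)benzene | COCOc1cccc(OCOC)c1 | intermediate
3 | 3,5-bis(MOMO)phenyl-Bpin | CC1(C)OB(OC1(C)C)c1cc(OCOC)cc(OCOC)c1 | intermediate
4 | 3,5-bis(methoxymethoxy)phenol | COCOc1cc(O)cc(OCOC)c1 | intermediate
5 | 2-hydroxy-4,6-bis(MOMO)benzaldehyde | COCOc1cc(O)c(C=O)c(OCOC)c1 | intermediate
6 | 5-bromo-2-methylpent-2-ene | CC(C)=CCCBr | starting material
7 | 1-[2-hydroxy-4,6-bis(MOMO)phenyl]-5-methylhex-4-en-1-ol (racemic) | COCOc1cc(O)c(C(O)CCC=C(C)C)c(OCOC)c1 | intermediate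
8 | 1-[2-hydroxy-4,6-bis(MOMO)phenyl]-5-methylhex-4-en-1-one | COCOc1cc(O)c(C(=O)CCC=C(C)C)c(OCOC)c1 | intermediate
9 | prenyl bromide | CC(C)=CCBr | starting material
10 | 2-prenyl-1,3-bis(methoxymethoxy)benzene | CC(C)=CCc1c(OCOC)cccc1OCOC | intermediate
11 | 2,4-bis(MOMO)-3-prenylbenzaldehyde | CC(C)=CCc1c(OCOC)ccc(C=O)c1OCOC | intermediate
12 | 2,4-bis(MOMO)-3-prenylbenzoic acid | CC(C)=CCc1c(OCOC)ccc(C(=O)O)c1OCOC | intermediate
13 | 2,4-bis(MOMO)-3-prenylbenzoyl chloride | CC(C)=CCc1c(OCOC)ccc(C(=O)Cl)c1OCOC | intermediate
14 | 1,3-diketone | COCOc1cc(O)c(C(=O)C(CC=C(C)C)C(=O)c2ccc(OCOC)c(CC=C(C)C)c2OCOC)c(OCOC)c1 | intermediate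
15 | Kuwanon T | CC(C)=CCc1c(O)ccc(-c2oc3cc(O)cc(O)c3c(=O)c2CC=C(C)C)c1O | target

## Step count
- Total steps: 12.
- Longest linear sequence: 8 (steps 1 → 2 → 3 → 4 → 5 → 6 → 11 → 12). The B-ring branch (steps 1, 7–10, then 11 and 12) is 7 steps.
- Ratio: 8/12 = 2/3.

## Three steps most likely to fail
1. **Step 8 (C4 lithiation/formylation of 10).** Benzylic/allylic deprotonation of the prenyl CH2 may compete with ring lithiation.
   Fallback: change the order. Brominate 2 with NBS at C4, do C2 lithiation and prenylation, then Br/Li exchange (t-BuLi, −78 °C) and DMF quench. This uses halogen–metal exchange instead of directed metalation.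
2. **Step 11 (hindered acylation and acyl transfer).** The bulky ortho-substituted aroyl chloride and the α-substituted ketone enolate may stall at the ester or give poor C-acylation.
   Fallback: change the coupling. Do a Claisen–Schmidt condensation of 8 with aldehyde 11 to give the α-prenyl-2'-hydroxychalcone, then I2/DMSO oxidative cyclisation to the protected flavone, then step 12.
3. **Steps 5/6 (Grignard addition to the magnesium phenoxide, then oxidation of the o-hydroxybenzylic alcohol).** The addition may be sluggish, and the alcohol may eliminate to an o-quinone methide.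
   Fallback: change the route to ketone 8. MOM-protect phenol 4 to 1,3,5-tris(MOMO)benzene, do directed lithiation and acylation with the Weinreb amide of 5-methylhex-4-enoic acid, then remove the MOM ortho to the ketone by chelation-assisted Lewis-acid cleavage (e.g. MgBr2).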